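**Strategy.** In 1-benzofuran numbering the bicycle is cut at O1–C7a. If C7 is imagined to bear an oxygen like C5, the six-membered ring gains a mirror plane containing C3a and C6: it is a 3,5-dimethoxycyclohexa-2,5-diene whose quaternary C3a is only prochiral. A chiral trivalent-iodine oxidant attacks one of the two enantiotopic enol ethers at C7a, and the acetic acid arm, masked in the flask as its silyl ester, closes the γ-lactone. One operation forms O1–C7a, sets C3a and C7a, and tells C5 from C7. The achiral precursor, 2-(1-farnesyl-3,5-dimethoxycyclohexa-2,5-dien-1-yl)acetic acid, comes from Birch reductive farnesylation of 3,5-dimethoxybenzoic acid and Arndt–Eistert homologation.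

Key step: step 4

Remark: farnesyl means (2E,6E)-3,7,11-trimethyldodeca-2,6,10-trien-1-yl; the target is (3aR,7aR) and cis-fused (lactone 13 has the same spatial arrangement although its descriptors read 3aS,7aS); the sense of induction of the oxidant cannot be assigned in advance, so dimethyl (2R,2'R)-2,2'-[(2-(diacetoxyiodo)-1,3-phenylene)bis(oxy)]dipropanoate, SMILES CC(=O)OI(OC(C)=O)c1c(O[C@H](C)C(=O)OC)cccc1O[C@H](C)C(=O)OC, written (R,R)-ArI(OAc)2, is assumed to select the enol ether that leads to the target and its (S,S)-enantiomer would be used otherwise; the reagent is made beforehand in a separate flask (Mitsunobu reaction of 2-iodoresorcinol with methyl (S)-lactate, then NaBO3·4H2O in AcOH) and is not counted as a step.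

Step 1
Reactants: 1 3,5-dimethoxybenzoic acid; 2 (2E,6E)-farnesyl bromide
Product: 4 1-[(2E,6E)-farnesyl]-3,5-dimethoxycyclohexa-2,5-diene-1-carboxylic acid, via dilithium dienediolate 3 (not isolated)
Conditions: Li (3.3 equiv), NH3(l)–THF, −78 °C; isoprene until colourless; 2 (1.2 equiv), −78 °C; NH4Cl; cold NaH2PO4 buffer (pH 5), Et2O
Reagents that add atoms: (2E,6E)-farnesyl bromide 2, CC(C)=CCC/C(C)=C/CC/C(C)=C/CBr
Why: Birch reductive alkylation: the benzoate takes up two electrons, ammonia protonates C4, and dienediolate 3 is C-alkylated by the primary allylic bromide at the carboxyl-bearing carbon, which builds the achiral quaternary carbon while both methyl enol ethers stay intact in the basic medium.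

Step 2
Reactants: 4 1-[(2E,6E)-farnesyl]-3,5-dimethoxycyclohexa-2,5-diene-1-carboxylic acid; 5 (trimethylsilyl)diazomethane
Product: 8 2-diazo-1-[1-((2E,6E)-farnesyl)-3,5-dimethoxycyclohexa-2,5-dien-1-yl]ethan-1-one, via acid chloride 6 (not isolated), via C-silyl diazoketone 7 (not isolated)
Conditions: Me2C=C(Cl)NMe2 (1.1 equiv), CH2Cl2, 0 °C; then 5 (1.5 equiv), Et3N (1.5 equiv), THF–MeCN, 0 °C; aq NaHCO3; Et3N-washed silica
Reagents that add atoms: (trimethylsilyl)diazomethane 5, C[Si](C)(C)C=[N+]=[N-]
Why: First half of an Arndt–Eistert homologation: the α-chloroenamine makes acid chloride 6 without releasing HCl, 6 (no α-hydrogen, so no ketene with Et3N) C-acylates the silyl diazomethane, and the C-silyl group of 7 is lost on aqueous work-up, so the acid-labile enol ethers never meet acid.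

Step 3
Reactants: 8 2-diazo-1-[1-((2E,6E)-farnesyl)-3,5-dimethoxycyclohexa-2,5-dien-1-yl]ethan-1-one
Product: 10 2-[1-((2E,6E)-farnesyl)-3,5-dimethoxycyclohexa-2,5-dien-1-yl]acetic acid, via ketene 9 (not isolated)
Conditions: hν (365 nm), Et3N (1 equiv), THF–H2O (10:1), rt; NaH2PO4 buffer (pH 5) work-up
Reagents that add atoms: water, O
Why: Wolff rearrangement (second half of the Arndt–Eistert homologation): loss of N2 with 1,2-shift of the quaternary ring carbon gives ketene 9, which water traps as the acid; light is used so that no metal carbenoid is generated next to the enol ethers, and the medium stays neutral to basic.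

Step 4
Reactants: 10 2-[1-((2E,6E)-farnesyl)-3,5-dimethoxycyclohexa-2,5-dien-1-yl]acetic acid
Product: 13 (3aS,7aS)-3a-[(2E,6E)-farnesyl]-5-methoxy-3a,7a-dihydro-1-benzofuran-2,7(3H,6H)-dione, via silyl ester 11 (not isolated), via iodanyl oxocarbenium triflate 12 (not isolated)
Conditions: N,O-bis(trimethylsilyl)acetamide (1.1 equiv), CH2Cl2, rt, then volatiles removed; (R,R)-ArI(OAc)2 (1.0 equiv), Me3SiOTf (0.2 equiv), 4 Å MS, CH2Cl2, −78 °C; sat. aq NaHCO3, −78 °C to rt; Et3N-washed silica
Reagents that add atoms: none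
Why: Proposed new method: Me3SiOTf turns the diacetate into the more electrophilic aryl(acetoxy)iodanyl triflate, one enol ether of 11 attacks its iodine through C7a on the ring face remote from the ester arm to give oxocarbenium ion 12, and the carbonyl oxygen of the silyl ester then expels the iodoarene from C7a with inversion, after which the silyl group and the O-methyl group at C7 pass to the two acetates (Me3SiOAc, MeOAc) and the C7 ketone remains. The closest known reaction types are the α-oxygenation of silyl enol ethers and the oxylactonisation of alkenyl esters and keto acids with lactate-derived chiral aryliodanes under Lewis acid activation, together with desymmetrisations of Birch-derived cyclohexa-2,5-dienes by other electrophiles. The lactone ring closes in a 5-exo-tet displacement that forms O1–C7a. C7a is set by this backside attack, which the short tether allows only on the face that carries C3, so the ring fusion must be cis; C3a becomes a stereocentre when one of the two enantiotopic enol ethers is chosen, and this choice rests on the chiral lactate arms of the reagent. The step needs group selectivity between the enol ethers (reagent control), face selectivity (tether), site selectivity over the three trisubstituted farnesyl alkenes (enol ethers are far more nucleophilic, no peracid is present and only 1.0 equiv of oxidant is used) and no aromatisation (blocked by quaternary C3a). Masking the acid as a silyl ester keeps the flask aprotic, so no acid is set free beside the enol ethers, the carboxyl group exchanges onto iodine far less readily than a free acid would, and no base is present that could take a proton from C6 of the ion and blur the distinction between C5 and C7.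

Step 5
Reactants: 13 (3aS,7aS)-3a-[(2E,6E)-farnesyl]-5-methoxy-3a,7a-dihydro-1-benzofuran-2,7(3H,6H)-dione
Product: 14 (3aS,7R,7aS)-3a-[(2E,6E)-farnesyl]-7-hydroxy-5-methoxy-3a,6,7,7a-tetrahydro-1-benzofuran-2(3H)-one
Conditions: NaBH4 (1.0 equiv), CeCl3·7H2O (1.0 equiv), MeOH–THF, −78 °C; pH 7 phosphate buffer
Reagents that add atoms: none
Why: Luche reduction: NaBH4/CeCl3 reduces the α-acyloxy ketone quickly at −78 °C and leaves lactone, enol ether and alkenes alone; hydride should enter anti to the C7a–O1 bond and place the C7 hydroxyl cis to O1, but the C7 configuration is of no consequence because C7 becomes sp2 in step 6.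

Step 6
Reactants: 14 (3aS,7R,7aS)-3a-[(2E,6E)-farnesyl]-7-hydroxy-5-methoxy-3a,6,7,7a-tetrahydro-1-benzofuran-2(3H)-one
Product: 16 (3aR,7aR)-3a-[(2E,6E)-farnesyl]-3a,7a-dihydro-1-benzofuran-2,5(3H,4H)-dione, via β-hydroxy ketone 15 (not isolated)
Conditions: 1 M aq HCl, THF, 0 °C to rt
Reagents that add atoms: water, O
Why: Acid hydrolysis of the methyl enol ether frees the C5 ketone (15) and the β-hydroxy ketone then loses water through its enol to the conjugated C6–C7 enone (aldol-type dehydration); C3a is quaternary and C7a is not touched, so both stereocentres are kept, and dilute acid at room temperature should not protonate the farnesyl alkenes.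

**Compound list**

1 | 3,5-dimethoxybenzoic acid | COc1cc(OC)cc(C(=O)O)c1 | starting material
2 | (2E,6E)-farnesyl bromide [(2E,6E)-1-bromo-3,7,11-trimethyldodeca-2,6,10-triene] | CC(C)=CCC/C(C)=C/CC/C(C)=C/CBr | starting material
3 | dilithium (3,5-dimethoxycyclohexa-2,5-dien-1-ylidene)methanediolate | [Li+].[Li+].[O-]C([O-])=C1C=C(OC)CC(OC)=C1 | intermediate (not isolated)
4 | 1-[(2E,6E)-farnesyl]-3,5-dimethoxycyclohexa-2,5-diene-1-carboxylic acid | CC(C)=CCC/C(C)=C/CC/C(C)=C/CC1(C(=O)O)C=C(OC)CC(OC)=C1 | intermediate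
5 | (trimethylsilyl)diazomethane | C[Si](C)(C)C=[N+]=[N-] | starting material
6 | 1-[(2E,6E)-farnesyl]-3,5-dimethoxycyclohexa-2,5-diene-1-carbonyl chloride | CC(C)=CCC/C(C)=C/CC/C(C)=C/CC1(C(=O)Cl)C=C(OC)CC(OC)=C1 | intermediate (not isolated)
7 | 2-diazo-1-[1-((2E,6E)-farnesyl)-3,5-dimethoxycyclohexa-2,5-dien-1-yl]-2-(trimethylsilyl)ethan-1-one | CC(C)=CCC/C(C)=C/CC/C(C)=C/CC1(C(=O)C(=[N+]=[N-])[Si](C)(C)C)C=C(OC)CC(OC)=C1 | intermediate (not isolated)
8 | 2-diazo-1-[1-((2E,6E)-farnesyl)-3,5-dimethoxycyclohexa-2,5-dien-1-yl]ethan-1-one | CC(C)=CCC/C(C)=C/CC/C(C)=C/CC1(C(=O)C=[N+]=[N-])C=C(OC)CC(OC)=C1 | intermediate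
9 | 2-[1-((2E,6E)-farnesyl)-3,5-dimethoxycyclohexa-2,5-dien-1-yl]ethen-1-one (ketene) | CC(C)=CCC/C(C)=C/CC/C(C)=C/CC1(C=C=O)C=C(OC)CC(OC)=C1 | intermediate (not isolated)
10 | 2-[1-((2E,6E)-farnesyl)-3,5-dimethoxycyclohexa-2,5-dien-1-yl]acetic acid | CC(C)=CCC/C(C)=C/CC/C(C)=C/CC1(CC(=O)O)C=C(OC)CC(OC)=C1 | intermediate
11 | trimethylsilyl 2-[1-((2E,6E)-farnesyl)-3,5-dimethoxycyclohexa-2,5-dien-1-yl]acetate | CC(C)=CCC/C(C)=C/CC/C(C)=C/CC1(CC(=O)O[Si](C)(C)C)C=C(OC)CC(OC)=C1 | intermediate (not isolated)
12 | silyl ester 11 in which C7a carries the aryl(acetoxy)iodanyl group trans to the ester arm and C7 is an O-methyl oxocarbenium ion, triflate salt | CC(C)=CCC/C(C)=C/CC/C(C)=C/C[C@]1(CC(=O)O[Si](C)(C)C)C=C(OC)CC(=[O+]C)[C@@H]1I(OC(C)=O)c1c(O[C@H](C)C(=O)OC)cccc1O[C@H](C)C(=O)OC.[O-]S(=O)(=O)C(F)(F)F | intermediate (not isolated)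
13 | (3aS,7aS)-3a-[(2E,6E)-farnesyl]-5-methoxy-3a,7a-dihydro-1-benzofuran-2,7(3H,6H)-dione (cis-fused) | CC(C)=CCC/C(C)=C/CC/C(C)=C/C[C@]12C=C(OC)CC(=O)[C@H]1OC(=O)C2 | intermediate
14 | (3aS,7R,7aS)-3a-[(2E,6E)-farnesyl]-7-hydroxy-5-methoxy-3a,6,7,7a-tetrahydro-1-benzofuran-2(3H)-one (hydroxyl cis to O1) | CC(C)=CCC/C(C)=C/CC/C(C)=C/C[C@]12C=C(OC)C[C@@H](O)[C@H]1OC(=O)C2 | intermediate
15 | (3aR,7R,7aS)-3a-[(2E,6E)-farnesyl]-7-hydroxy-3a,6,7,7a-tetrahydro-1-benzofuran-2,5(3H,4H)-dione | CC(C)=CCC/C(C)=C/CC/C(C)=C/C[C@]12CC(=O)C[C@@H](O)[C@H]1OC(=O)C2 | intermediate (not isolated)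
16 | (3aR,7aR)-3a-[(2E,6E)-farnesyl]-3a,7a-dihydro-1-benzofuran-2,5(3H,4H)-dione | CC(C)=CCC/C(C)=C/CC/C(C)=C/C[C@]12CC(=O)C=C[C@H]1OC(=O)C2 | target

**Totals.** Total steps: 6 (the preparation of the chiral oxidant is not counted). Longest linear sequence: 6 steps from 1.

**Steps most likely to fail**

Step 4 (key step). The reagent may discriminate poorly between the two enantiotopic enol ethers. The remaining enol ether of 13 may be oxidised a second time, although this would consume mainly the minor enantiomer, whose free enol ether is the one the reagent prefers. A shift of the C4=C5 enol ether into conjugation with C7 would be harmless, since steps 5 and 6 would convert that isomer into the same enone. The fallback uses known reactions only; it sets out from 10 and rejoins the route at 16. Hydrolytic α-bromination of one enol ether with N-bromosuccinimide (NaHCO3, THF–H2O, −20 °C) should give the racemic bromo keto acid F1. On warming, its carboxylate should close the lactone by intramolecular O-alkylation, the cis-bromo epimer equilibrating by enolisation, to give the racemic keto lactone F2. NaBH4/CeCl3·7H2O reduction should give the racemic alcohol F3. Esterification with (S)-naproxen (EDC·HCl, DMAP, CH2Cl2) and chromatographic separation of the two diastereomers should give the naproxen ester F4 of the (3aS,7R,7aS) series. Dilute aqueous HCl in THF (enol ether hydrolysis) and then Et3N (E1cB loss of the carboxylate) should convert it into 16.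

Step 2. Acid chloride 6 may ionise with loss of CO and aromatise, or the bulky silyl diazomethane may acylate too slowly at the neopentyl carbonyl. The fallback sets out from 4, bypasses steps 2 and 3, and rejoins at 10; it runs under basic conditions throughout. LiAlH4 (THF, 0 °C to reflux) should give the neopentyl alcohol F5. Parikh–Doering oxidation (SO3·pyridine, DMSO, Et3N) should give the aldehyde F6. Reductive cyanation with tosylmethyl isocyanide (KOt-Bu, DME, −30 °C, then MeOH, reflux) should give the nitrile F7. Hydrolysis (KOH, aqueous ethylene glycol, 120 °C, buffered acidification) should return 10.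

Step 6. Loss of water from the β-hydroxy ketone may stall because the neighbouring C7a–O bond disfavours positive charge at C7, and stronger acid would risk proton-initiated cyclisation of the farnesyl chain. The fallback sets out from 15, isolated after the hydrolysis, and rejoins at 16. MsCl and Et3N (CH2Cl2, 0 °C) should give the mesylate F8, which should undergo E1cB elimination in the same flask (DBU if needed) to 16.

**Further compounds**

F1 | step 4 | racemic 2-[2-bromo-1-((2E,6E)-farnesyl)-5-methoxy-3-oxocyclohex-5-en-1-yl]acetic acid, bromine trans to the acetic acid arm (one enantiomer drawn) | CC(C)=CCC/C(C)=C/CC/C(C)=C/C[C@]1(CC(=O)O)C=C(OC)CC(=O)[C@@H]1Br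
F2 | step 4 | racemic cis-3a-[(2E,6E)-farnesyl]-5-methoxy-3a,7a-dihydro-1-benzofuran-2,7(3H,6H)-dione (one enantiomer drawn) | CC(C)=CCC/C(C)=C/CC/C(C)=C/C[C@]12C=C(OC)CC(=O)[C@H]1OC(=O)C2
F3 | step 4 | racemic 3a-[(2E,6E)-farnesyl]-7-hydroxy-5-methoxy-3a,6,7,7a-tetrahydro-1-benzofuran-2(3H)-one, relative configuration as in 14 (one enantiomer drawn) | CC(C)=CCC/C(C)=C/CC/C(C)=C/C[C@]12C=C(OC)C[C@@H](O)[C@H]1OC(=O)C2
F4 | step 4 | (3aS,7R,7aS)-3a-[(2E,6E)-farnesyl]-5-methoxy-2-oxo-2,3,3a,6,7,7a-hexahydro-1-benzofuran-7-yl (2S)-2-(6-methoxynaphthalen-2-yl)propanoate | CC(C)=CCC/C(C)=C/CC/C(C)=C/C[C@]12C=C(OC)C[C@@H](OC(=O)[C@@H](C)c3ccc4cc(OC)ccc4c3)[C@H]1OC(=O)C2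
F5 | step 2 | [1-((2E,6E)-farnesyl)-3,5-dimethoxycyclohexa-2,5-dien-1-yl]methanol | CC(C)=CCC/C(C)=C/CC/C(C)=C/CC1(CO)C=C(OC)CC(OC)=C1
F6 | step 2 | 1-[(2E,6E)-farnesyl]-3,5-dimethoxycyclohexa-2,5-diene-1-carbaldehyde | CC(C)=CCC/C(C)=C/CC/C(C)=C/CC1(C=O)C=C(OC)CC(OC)=C1
F7 | step 2 | 2-[1-((2E,6E)-farnesyl)-3,5-dimethoxycyclohexa-2,5-dien-1-yl]acetonitrile | CC(C)=CCC/C(C)=C/CC/C(C)=C/CC1(CC#N)C=C(OC)CC(OC)=C1
F8 | step 6 | (3aR,7R,7aS)-3a-[(2E,6E)-farnesyl]-2,5-dioxooctahydro-1-benzofuran-7-yl methanesulfonate | CC(C)=CCC/C(C)=C/CC/C(C)=C/C[C@]12CC(=O)C[C@@H](OS(C)(=O)=O)[C@H]1OC(=O)C2
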